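Ring A is a hexasubstituted resorcylate. Its C4 and C6 hydroxyls, C1 ester and C2 methyl are the imprint of a folded 3,5,7-triketo ester. Everything rests on cutting the ring A C1–C2 bond. This spares the route an Ullmann-type union of two crowded arenes, because the bridging oxygen is alkylated onto an sp3 carbon before ring A exists. Precursor 10 is a methyl 3,5-dioxohexanoate with a methyl on chain C4, the ring B aryloxy group on chain C6 and a dioxolane-masked acetyl (chain C7, C8). One acid-then-buffer operation frees C7, joins chain C2 to C7, dehydrates and aromatizes, delivering the complete diaryl ether.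

Key step: step 7

**Numbering**
- Ring A: C1 (CO2Me), C2 (CH3), C3 (OAr), C4 (OH), C5 (CH3), C6 (OH).
- Ring B: C1' (carboxyl), C2' (ether O), C3' (CHO), C4' (OH), C5' (Cl), C6' (CH3).
- Chain: C1 (ester carbon) to C8 (terminal methyl).

**Remark on protecting groups:** the dioxolane carbon sits next to a carbon that bears both an aryloxy and an acyl group, so it ionizes slowly. Acid strong enough to install or open it would also strip an aryl MOM ether or a tert-butyl ester. Ring B therefore carries an allyl ester, which is inert to acid, shielded by two ortho groups and removed with zerovalent palladium. The MOM group only steers step 4 and is shed on purpose in step 5.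

**Remark on stereochemistry:** the target is achiral. The stereocentres at chain C4, C6 and C7 arise as mixtures and vanish in step 7.

Step 1
Reactants: 1 orsellinic acid (2,4-dihydroxy-6-methylbenzoic acid)
Product: 2 allyl 2,4-dihydroxy-6-methylbenzoate
Conditions: allyl bromide (1.1 equiv), KHCO3 (1.2 equiv), DMF, rt
Reagents that add atoms: allyl bromide, C=CCBr
Why: Carboxylate SN2 alkylation, in which KHCO3 ionizes only the acid and leaves both phenols protonated, and room temperature avoids decarboxylation of the electron-rich acid.

Step 2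
Reactants: 2 allyl 2,4-dihydroxy-6-methylbenzoate
Product: 3 allyl 3-chloro-4,6-dihydroxy-2-methylbenzoate (chlorine on ring B C5')
Conditions: SO2Cl2 (1.0 equiv), Et2O, 0 °C, dark
Reagents that add atoms: sulfuryl chloride, O=S(=O)(Cl)Cl
Why: Electrophilic aromatic chlorination, which in 2,4-dihydroxy-6-alkylbenzoates should prefer C5' (para to the chelated hydroxyl, ortho to the free one) over the position between the two oxygens, and the resorcinol ring should react far faster than the allyl alkene.

Step 3
Reactants: 3 allyl 3-chloro-4,6-dihydroxy-2-methylbenzoate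
Product: 4 allyl 3-chloro-6-hydroxy-4-(methoxymethoxy)-2-methylbenzoate
Conditions: MOMCl (1.05 equiv), iPr2NEt, CH2Cl2, 0 °C
Reagents that add atoms: chloromethyl methyl ether, COCCl
Why: Regioselective Williamson-type etherification, because the C4' hydroxyl is free and the more acidic one while the C2' hydroxyl is tied up in a hydrogen bond to the ester carbonyl.

Step 4
Reactants: 4 allyl 3-chloro-6-hydroxy-4-(methoxymethoxy)-2-methylbenzoate; 5 methyl 2-chloro-3-oxobutanoate (racemic)
Product: 6 allyl 3-chloro-6-[(1-methoxy-1,3-dioxobutan-2-yl)oxy]-4-(methoxymethoxy)-2-methylbenzoate (racemic)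
Conditions: 5 (1.5 equiv), K2CO3, DMF, 50 °C, no iodide additive
Reagents that add atoms: none
Why: Williamson O-alkylation (SN2) of the only free phenoxide by an α-chloro-β-keto ester is the standard entry to 2-aryloxyacetoacetates, and the new centre (chain C6) is racemic and is erased later.

Step 5
Reactants: 6 allyl 3-chloro-6-[(1-methoxy-1,3-dioxobutan-2-yl)oxy]-4-(methoxymethoxy)-2-methylbenzoate
Product: 7 allyl 3-chloro-4-hydroxy-6-[2-methoxy-1-(2-methyl-1,3-dioxolan-2-yl)-2-oxoethoxy]-2-methylbenzoate (racemic)
Conditions: HOCH2CH2OH (5 equiv), TsOH·H2O (0.2 equiv), PhH, Dean–Stark, reflux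
Reagents that add atoms: ethylene glycol, OCCO
Why: Acid-catalysed ketalization with azeotropic water removal is routine for 2-substituted acetoacetates, the same acid hands the MOM methylene to the glycol by transacetalization now that its steering role is over, and the doubly ortho-flanked allyl benzoate should neither exchange nor ionize.

Step 6
Reactants: 7 allyl 3-chloro-4-hydroxy-6-[2-methoxy-1-(2-methyl-1,3-dioxolan-2-yl)-2-oxoethoxy]-2-methylbenzoate; 8 methyl 3-oxopentanoate
Product: 10 methyl 6-[2-(allyloxycarbonyl)-4-chloro-5-hydroxy-3-methylphenoxy]-4-methyl-6-(2-methyl-1,3-dioxolan-2-yl)-3,5-dioxohexanoate (diastereomer/enol mixture), via dilithium dianion of methyl 3-oxopentanoate 9 (not isolated)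
Conditions: 8 (4 equiv), LiN(iPr)2 (8 equiv), THF, −78 to 0 °C; then 7, −78 to −20 °C; AcOH quench
Reagents that add atoms: none
Why: Claisen-type γ-acylation of a β-keto ester dianion (Weiler dianion) by an ester, in which the γ-carbanion is the reactive terminus, the inductively activated α-aryloxy methyl ester is the only accessible acyl donor (the ring B ester is flanked twice and sits on a phenoxide), surplus dianion absorbs the phenol proton and the acidic product, and the C4/C6 centres may stay a mixture because both vanish in step 7.

Step 7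
Reactants: 10 methyl 6-[2-(allyloxycarbonyl)-4-chloro-5-hydroxy-3-methylphenoxy]-4-methyl-6-(2-methyl-1,3-dioxolan-2-yl)-3,5-dioxohexanoate
Product: 13 methyl 3-[2-(allyloxycarbonyl)-4-chloro-5-hydroxy-3-methylphenoxy]-4,6-dihydroxy-2,5-dimethylbenzoate, via free triketo ester 11 (not isolated), via cyclic aldol adduct 12 (not isolated)
Conditions: conc. HCl–MeOH (1:5), 50 °C; then NaOAc to pH 5–6, 50 °C
Reagents that add atoms: none
Why: Methanolic aqueous HCl opens the dioxolane to the chain C7 methyl ketone 11; methanol as solvent makes any exchange at the C1 methyl ester degenerate, and the doubly ortho-flanked allyl benzoate does not react. The chain C2=C3 enol of the β-keto ester (its enolate once the acetate buffer is set) adds to C7, which forges the chain C2–C7 bond (ring A C1–C2) and gives carbinol 12; loss of water across C2–C7 and enolization of the C3 and C5 ketones then make the resorcinol irreversibly. The closest known reaction type is the biomimetic aldol cyclization of 3,5,7-triketo esters to orsellinate-type resorcylates. The six-membered ring closes 6-(enolendo)-exo-trig when counted through the C2=C3 enol (6-(enolexo)-exo-trig through the ester enolate), both favoured modes, and the stereocentres at chain C4, C6 and C7 are all erased, so none needs control. The step needs C2-to-C7 closure over Claisen closure (C6 onto C1), over the reverse aldol (C8 onto C3) and over oxygen cyclization to pyranones. The Claisen product would carry both acetyl and aryloxy on C6, has no path to a benzene ring and reopens by retro-Claisen; C2 is doubly activated whereas C8 is a plain methyl ketone position; dilute protic acid followed by acetate buffer avoids the dehydrating acids and amidine bases that drive pyranone formation, and the deactivated ring B carbon C3' is too poor a nucleophile to capture C7 as a benzofuran.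

Step 8
Reactants: 13 methyl 3-[2-(allyloxycarbonyl)-4-chloro-5-hydroxy-3-methylphenoxy]-4,6-dihydroxy-2,5-dimethylbenzoate
Product: 15 methyl 3-[2-(allyloxycarbonyl)-4-chloro-6-formyl-5-hydroxy-3-methylphenoxy]-4,6-dihydroxy-2,5-dimethylbenzoate, via hydroxymethyl intermediate 14 (not isolated)
Conditions: MgCl2 (6 equiv), Et3N (12 equiv), (CH2O)n (20 equiv), MeCN, reflux; 1 M HCl work-up
Reagents that add atoms: paraformaldehyde (reacts as formaldehyde), C=O
Why: Casnati–Skattebøl ortho-formylation, in which the magnesium phenoxide of the C4' hydroxyl delivers formaldehyde to its only free ortho carbon C3' to give 14, a second formaldehyde oxidizes 14 by hydride transfer, and ring A has no free position, so its two phenols only consume reagent.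

Step 9
Reactants: 15 methyl 3-[2-(allyloxycarbonyl)-4-chloro-6-formyl-5-hydroxy-3-methylphenoxy]-4,6-dihydroxy-2,5-dimethylbenzoate
Product: 16 3-chloro-6-[2,4-dihydroxy-5-(methoxycarbonyl)-3,6-dimethylphenoxy]-5-formyl-4-hydroxy-2-methylbenzoic acid (target)
Conditions: Pd(PPh3)4 (5 mol%), TolSO2Na (1.5 equiv), THF–MeOH, rt; 1 M HCl work-up
Reagents that add atoms: none
Why: Tsuji–Trost-type deallylation, in which zerovalent palladium ionizes the ester at the remote allyl terminus (so the crowding at the carbonyl is irrelevant), the sulfinate traps the allyl unit without condensing with the aldehyde, and the aryl chloride, methyl ester and phenols should be untouched at room temperature.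

**Compound list**
1 | orsellinic acid | Cc1cc(O)cc(O)c1C(=O)O | starting material
2 | allyl 2,4-dihydroxy-6-methylbenzoate | C=CCOC(=O)c1c(C)cc(O)cc1O | intermediate
3 | allyl 3-chloro-4,6-dihydroxy-2-methylbenzoate | C=CCOC(=O)c1c(C)c(Cl)c(O)cc1O | intermediate
4 | allyl 3-chloro-6-hydroxy-4-(methoxymethoxy)-2-methylbenzoate | C=CCOC(=O)c1c(C)c(Cl)c(OCOC)cc1O | intermediate
5 | methyl 2-chloro-3-oxobutanoate (racemic) | CC(=O)C(Cl)C(=O)OC | starting material
6 | allyl 3-chloro-6-[(1-methoxy-1,3-dioxobutan-2-yl)oxy]-4-(methoxymethoxy)-2-methylbenzoate (racemic) | C=CCOC(=O)c1c(C)c(Cl)c(OCOC)cc1OC(C(C)=O)C(=O)OC | intermediate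
7 | allyl 3-chloro-4-hydroxy-6-[2-methoxy-1-(2-methyl-1,3-dioxolan-2-yl)-2-oxoethoxy]-2-methylbenzoate (racemic) | C=CCOC(=O)c1c(C)c(Cl)c(O)cc1OC(C(=O)OC)C2(C)OCCO2 | intermediate
8 | methyl 3-oxopentanoate | CCC(=O)CC(=O)OC | starting material
9 | dilithium dianion (bis-enolate) of methyl 3-oxopentanoate | CC=C([O-])C=C([O-])OC.[Li+].[Li+] | intermediate
10 | methyl 6-[2-(allyloxycarbonyl)-4-chloro-5-hydroxy-3-methylphenoxy]-4-methyl-6-(2-methyl-1,3-dioxolan-2-yl)-3,5-dioxohexanoate (mixture of diastereomers and enol forms) | COC(=O)CC(=O)C(C)C(=O)C(Oc1cc(O)c(Cl)c(C)c1C(=O)OCC=C)C2(C)OCCO2 | intermediate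
11 | methyl 6-[2-(allyloxycarbonyl)-4-chloro-5-hydroxy-3-methylphenoxy]-4-methyl-3,5,7-trioxooctanoate (mixture) | COC(=O)CC(=O)C(C)C(=O)C(Oc1cc(O)c(Cl)c(C)c1C(=O)OCC=C)C(C)=O | intermediate
12 | methyl 3-[2-(allyloxycarbonyl)-4-chloro-5-hydroxy-3-methylphenoxy]-2-hydroxy-2,5-dimethyl-4,6-dioxocyclohexane-1-carboxylate (mixture of diastereomers) | COC(=O)C1C(=O)C(C)C(=O)C(Oc2cc(O)c(Cl)c(C)c2C(=O)OCC=C)C1(C)O | intermediate
13 | methyl 3-[2-(allyloxycarbonyl)-4-chloro-5-hydroxy-3-methylphenoxy]-4,6-dihydroxy-2,5-dimethylbenzoate | COC(=O)c1c(C)c(Oc2cc(O)c(Cl)c(C)c2C(=O)OCC=C)c(O)c(C)c1O | intermediate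
14 | methyl 3-[2-(allyloxycarbonyl)-4-chloro-5-hydroxy-6-(hydroxymethyl)-3-methylphenoxy]-4,6-dihydroxy-2,5-dimethylbenzoate | COC(=O)c1c(C)c(Oc2c(CO)c(O)c(Cl)c(C)c2C(=O)OCC=C)c(O)c(C)c1O | intermediate
15 | methyl 3-[2-(allyloxycarbonyl)-4-chloro-6-formyl-5-hydroxy-3-methylphenoxy]-4,6-dihydroxy-2,5-dimethylbenzoate | COC(=O)c1c(C)c(Oc2c(C=O)c(O)c(Cl)c(C)c2C(=O)OCC=C)c(O)c(C)c1O | intermediate
16 | 3-chloro-6-[2,4-dihydroxy-5-(methoxycarbonyl)-3,6-dimethylphenoxy]-5-formyl-4-hydroxy-2-methylbenzoic acid | COC(=O)c1c(C)c(Oc2c(C=O)c(O)c(Cl)c(C)c2C(=O)O)c(O)c(C)c1O | target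

Total step count: 9. Longest linear sequence: 9 steps (1 to 16).

**Steps most likely to fail**

**Step 7 (key step).** Once the dioxolane opens, attack of the chain C3 enol oxygen on C7 and dehydration may outrun carbon–carbon closure, or acid methanolysis may clip the acetyl group from the 2-aryloxy-1,3-diketone. The fallback accepts the oxygen cyclization and uses the heterocycle as a stable store of the triketide. It sets out from 10. Neat CF3CO2H at rt should open the ketal and dehydrate to methyl 2-{5-[2-(allyloxycarbonyl)-4-chloro-5-hydroxy-3-methylphenoxy]-3,6-dimethyl-4-oxo-4H-pyran-2-yl}acetate F1. NaOMe in MeOH at 50 °C then adds to the pyranone and reopens it to the triketide enolate, in a medium where acid-driven dehydration is impossible. The chain C2 carbanion closes onto C7, which is the known base-induced recyclization of 2-(alkoxycarbonylmethyl)-4-pyranones to resorcylates. The fallback comes back to the route at 13.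

**Step 6.** Proton transfer from chain C6–H of 7 to the dianion, followed by β-elimination that opens the dioxolane, may compete with slow attack on the neopentyl-like ester carbonyl. The fallback swaps acyl substitution for carbonyl addition plus oxidation and sets out from 7. iBu2AlH (2.2 equiv, CH2Cl2, −78 °C) should stop at allyl 3-chloro-4-hydroxy-2-methyl-6-[1-(2-methyl-1,3-dioxolan-2-yl)-2-oxoethoxy]benzoate F2. Dianion 9 adds to this aldehyde at −78 °C faster than it can deprotonate it, giving methyl 6-[2-(allyloxycarbonyl)-4-chloro-5-hydroxy-3-methylphenoxy]-5-hydroxy-4-methyl-6-(2-methyl-1,3-dioxolan-2-yl)-3-oxohexanoate F3. Dess–Martin periodinane (CH2Cl2, rt) oxidizes the C5 carbinol, and the electron-poor chlorophenol should be spared. The fallback comes back to the route at 10.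

**Step 4.** The chloride is largely parked as its enolate and the phenoxide is chelated and flanked by the ester. The SN2 step may therefore be slower than self-condensation of 5 or base-induced loss of the acetyl group from 6. The fallback forms the same C–O bond under neutral conditions by carbenoid O–H insertion and sets out from 4. Methyl 2-diazo-3-oxobutanoate F4 is made by Regitz diazo transfer to methyl acetoacetate (4-acetamidobenzenesulfonyl azide, Et3N, MeCN). It is added slowly to 4 and Rh2(OAc)4 (1 mol%) in CH2Cl2 at reflux. The fallback comes back to the route at 6.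

**Further compounds**
F1 | step 7 | methyl 2-{5-[2-(allyloxycarbonyl)-4-chloro-5-hydroxy-3-methylphenoxy]-3,6-dimethyl-4-oxo-4H-pyran-2-yl}acetate | COC(=O)CC1=C(C)C(=O)C(Oc2cc(O)c(Cl)c(C)c2C(=O)OCC=C)=C(C)O1
F2 | step 6 | allyl 3-chloro-4-hydroxy-2-methyl-6-[1-(2-methyl-1,3-dioxolan-2-yl)-2-oxoethoxy]benzoate (racemic) | O=CC(Oc1cc(O)c(Cl)c(C)c1C(=O)OCC=C)C2(C)OCCO2
F3 | step 6 | methyl 6-[2-(allyloxycarbonyl)-4-chloro-5-hydroxy-3-methylphenoxy]-5-hydroxy-4-methyl-6-(2-methyl-1,3-dioxolan-2-yl)-3-oxohexanoate (mixture of diastereomers) | COC(=O)CC(=O)C(C)C(O)C(Oc1cc(O)c(Cl)c(C)c1C(=O)OCC=C)C2(C)OCCO2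
F4 | step 4 | methyl 2-diazo-3-oxobutanoate | CC(=O)C(=[N+]=[N-])C(=O)OC
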